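Cuts: the two EE acetals and the CHO/CH2OH level; the ketone C–C8 bond between ring A and chromene ring B (aryllithium + lactone); the prenyl O–CH2 bond; the CH2 carbon of a ring-A phthalide (directed lithiation); and the C4–C4a and O1–C2 bonds of pyran ring C, cut together to 2-bromoresorcinol and prenal.
Forward order: ring C is closed on ring B in step 1. Ring A is built separately as a phthalide (temporary lactone ring D). The C8-lithiated chromene opens ring D and joins the halves, and oxidation plus acetal hydrolysis finish the route.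
Enabling feature: ring C is the closed valence isomer of the 1-oxatriene O1=C8a–C4a=C4–C3=C2. C4a is ortho to O1 and para to O7, so it is the nucleophilic carbon of a resorcinol, and C8 lies on that resorcinol's mirror plane, so a C8-blocked symmetric precursor can give only one chromene.
Helpers: Br at C8 blocks the carbon between the oxygens and later serves as the lithiation handle (lost in step 9). Lactone ring D holds the future CHO carbon at the alcohol level, so the 2-formylbenzophenone never meets the amine catalyst or an organolithium (such compounds condense with primary amines to isoindolinones and undergo base-induced Cannizzaro–Tishchenko-type lactonisation); it is opened in step 9 and oxidised in step 10. The EE acetals are removed in step 11.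
Stereochemistry: the target has no stereocentre. C3=C4 is cis by ring constraint and the prenyl alkene is not stereogenic.

Key step: step 1

Assumption: the 1-ethoxyethyl (EE) acetal carbons are stereogenic but transient. EE compounds are carried as stereoisomer mixtures and drawn without configuration. The target is drawn as its open keto-aldehyde tautomer.

Step 1
Reactants: 1 2-bromobenzene-1,3-diol (2-bromoresorcinol); 2 3-methylbut-2-enal (prenal)
Product: 4 8-bromo-2,2-dimethyl-2H-chromen-7-ol, via o-quinone methide 3 (not isolated)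
Conditions: ethylenediammonium diacetate (EDDA, 10 mol %), toluene, reflux, Dean–Stark; 2 (1.0 equiv) added slowly to 1 (1.2 equiv)
Reagents that add atoms: none
Why: Under amine-salt catalysis (iminium activation of 2), C4 of 1, which is ortho to one OH and para to the other, attacks the aldehyde carbon in 1,2-fashion, and loss of water gives o-quinone methide 3, a 1-oxatriene O=C–C=CH–CH=CMe2; this forms the C4–C4a bond. Compound 3 then closes ring C by a thermally allowed disrotatory oxa-6π electrocyclisation that forms the O1–C2 bond and restores the aromaticity of ring B, so both pyran bonds arise in one flask. The closest known reaction type is the formal [3+3] chromenylation of resorcinols with α,β-unsaturated aldehydes (Knoevenagel-type condensation/oxa-6π cascade). No stereocentre is created, because C2 carries two methyl groups. Regiochemistry needs no control: 1 is mirror-symmetric, its two C–H/OH pairs are equivalent, and the bromine blocks the carbon between the oxygens that would lead to the 5-hydroxy isomer. The β,β-disubstitution of 2 disfavours conjugate addition, and a second annulation at C6 of 4 is held back by the excess of 1 and the slow addition of 2.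

Step 2
Reactants: 4 8-bromo-2,2-dimethyl-2H-chromen-7-ol
Product: 5 8-bromo-7-(1-ethoxyethoxy)-2,2-dimethyl-2H-chromene
Conditions: ethyl vinyl ether (3 equiv), PPTS (5 mol %), CH2Cl2, rt
Reagents that add atoms: ethyl vinyl ether, C=COCC
Why: Acid-catalysed addition of the phenol to the enol ether (acetal protection) should proceed under PPTS without touching the chromene alkene, and the acetal oxygen later helps to stabilise the neighbouring aryllithium.

Step 3
Reactants: 6 1-bromo-2,5-dimethoxy-4-methylbenzene
Product: 8 N,N-diethyl-2,5-dimethoxy-4-methylbenzamide, via aryllithium 7 (not isolated)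
Conditions: n-BuLi (1.05 equiv), THF, −78 °C; then Et2NCOCl, −78 °C to rt
Reagents that add atoms: N,N-diethylcarbamoyl chloride, CCN(CC)C(=O)Cl
Why: Fast bromine–lithium exchange followed by acylation of the aryllithium with a carbamoyl chloride is a standard entry to tertiary benzamides.

Step 4
Reactants: 8 N,N-diethyl-2,5-dimethoxy-4-methylbenzamide
Product: 10 N,N-diethyl-2-formyl-3,6-dimethoxy-4-methylbenzamide, via ortho-lithiated amide 9 (not isolated)
Conditions: s-BuLi (1.2 equiv), TMEDA, THF, −78 °C; then DMF; H2O
Reagents that add atoms: N,N-dimethylformamide, CN(C)C=O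
Why: Directed ortho-metalation works here because the only free position ortho to the amide is also ortho to a methoxy group, so both directors cooperate and DMF formylates that carbon.

Step 5
Reactants: 10 N,N-diethyl-2-formyl-3,6-dimethoxy-4-methylbenzamide
Product: 12 4,7-dimethoxy-5-methylisobenzofuran-1(3H)-one, via hydroxymethyl amide 11 (not isolated)
Conditions: NaBH4, MeOH, 0 °C; then 6 M aq HCl, reflux
Reagents that add atoms: none
Why: Borohydride reduction of the aldehyde and acid-catalysed lactonisation of the 2-(hydroxymethyl)benzamide with loss of diethylamine is the classical phthalide synthesis.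

Step 6
Reactants: 12 4,7-dimethoxy-5-methylisobenzofuran-1(3H)-one
Product: 13 4,7-dihydroxy-5-methylisobenzofuran-1(3H)-one
Conditions: BBr3 (3 equiv), CH2Cl2, −78 °C to rt; H2O
Reagents that add atoms: none
Why: Lewis-acid cleavage of aryl methyl ethers with BBr3 should remove both methyl groups, and phthalide lactones tolerate this reagent.

Step 7
Reactants: 13 4,7-dihydroxy-5-methylisobenzofuran-1(3H)-one
Product: 14 7-(1-ethoxyethoxy)-4-hydroxy-5-methylisobenzofuran-1(3H)-one
Conditions: 1-chloroethyl ethyl ether (1.0 equiv), i-Pr2NEt (1.1 equiv), CH2Cl2, −20 to 0 °C, argon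
Reagents that add atoms: 1-chloroethyl ethyl ether, CCOC(C)Cl
Why: In this base-mediated O-alkylation with an α-chloro ether, O7–H is the more acidic phenol (ortho to the lactone carbonyl) with one free ortho position, whereas O4–H is flanked by CH3 and the lactone CH2, so one equivalent of reagent should acetalise O7 first, and misdirected material can be returned to 13 by mild acid.

Step 8
Reactants: 14 7-(1-ethoxyethoxy)-4-hydroxy-5-methylisobenzofuran-1(3H)-one; 15 1-bromo-3-methylbut-2-ene (prenyl bromide)
Product: 16 7-(1-ethoxyethoxy)-5-methyl-4-[(3-methylbut-2-en-1-yl)oxy]isobenzofuran-1(3H)-one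
Conditions: K2CO3 (1.5 equiv), DMF, rt
Reagents that add atoms: none
Why: Williamson etherification (SN2 at the primary allylic bromide) acts on the only remaining phenol, and the acetal and lactone tolerate K2CO3.

Step 9
Reactants: 5 8-bromo-7-(1-ethoxyethoxy)-2,2-dimethyl-2H-chromene; 16 7-(1-ethoxyethoxy)-5-methyl-4-[(3-methylbut-2-en-1-yl)oxy]isobenzofuran-1(3H)-one
Product: 19 [2-(1-ethoxyethoxy)-6-(hydroxymethyl)-4-methyl-5-(3-methylbut-2-enyloxy)phenyl][7-(1-ethoxyethoxy)-2,2-dimethyl-2H-chromen-8-yl]methanone, via chromenyllithium 17 (not isolated), via lithium hemiketal alkoxide 18 (not isolated)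
Conditions: 5 (1.2 equiv), n-BuLi (1.15 equiv), THF, −78 °C; then 16 (1.0 equiv), −78 to −20 °C; H2O
Reagents that add atoms: none
Why: Bromine–lithium exchange gives an aryllithium flanked by two coordinating oxygens that should add once to the planar, tied-back lactone carbonyl (acyl substitution with an internal leaving group); adduct 18 and the tetra-ortho-substituted ketone resist a second addition, and 19 is drawn as the open form of a ketone/hemiketal tautomer pair.

Step 10
Reactants: 19 the hydroxy ketone from step 9
Product: 20 3-(1-ethoxyethoxy)-2-[7-(1-ethoxyethoxy)-2,2-dimethyl-2H-chromene-8-carbonyl]-5-methyl-6-(3-methylbut-2-enyloxy)benzaldehyde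
Conditions: Dess–Martin periodinane (1.3 equiv), pyridine (5 equiv), CH2Cl2, 0 °C to rt
Reagents that add atoms: none
Why: Dess–Martin oxidation acts on the primary benzylic alcohol of the open tautomer (the tertiary hemiketal cannot be oxidised and drains through the equilibrium), and pyridine buffers the acetic acid so that the acetals persist.

Step 11
Reactants: 20 the bis-EE keto aldehyde from step 10
Product: 21 3-hydroxy-2-(7-hydroxy-2,2-dimethyl-2H-chromene-8-carbonyl)-5-methyl-6-[(3-methylbut-2-en-1-yl)oxy]benzaldehyde (target)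
Conditions: 0.5 M aq HCl, THF, 0 °C to rt
Reagents that add atoms: none
Why: Acid hydrolysis of the two aryl alkyl acetals is much faster than ionisation of an aryl prenyl ether, so dilute acid should free both ketone-chelated phenols and leave the prenyl ether, chromene and aldehyde intact.

Compound list
1 | 2-bromobenzene-1,3-diol | Oc1cccc(O)c1Br | starting material
2 | 3-methylbut-2-enal | CC(C)=CC=O | starting material
3 | (Z)-2-bromo-3-hydroxy-6-(3-methylbut-2-en-1-ylidene)cyclohexa-2,4-dien-1-one (not isolated; the geometry that can close) | CC(C)=C/C=C1/C=CC(O)=C(Br)C1=O | intermediate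
4 | 8-bromo-2,2-dimethyl-2H-chromen-7-ol | CC1(C)C=Cc2ccc(O)c(Br)c2O1 | intermediate
5 | 8-bromo-7-(1-ethoxyethoxy)-2,2-dimethyl-2H-chromene (racemic acetal) | CCOC(C)Oc1ccc2C=CC(C)(C)Oc2c1Br | intermediate
6 | 1-bromo-2,5-dimethoxy-4-methylbenzene | COc1cc(Br)c(OC)cc1C | starting material
7 | (2,5-dimethoxy-4-methylphenyl)lithium (not isolated) | COc1cc([Li])c(OC)cc1C | intermediate
8 | N,N-diethyl-2,5-dimethoxy-4-methylbenzamide | CCN(CC)C(=O)c1cc(OC)c(C)cc1OC | intermediate
9 | [2-(diethylcarbamoyl)-3,6-dimethoxy-5-methylphenyl]lithium (not isolated) | CCN(CC)C(=O)c1c([Li])c(OC)c(C)cc1OC | intermediate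
10 | N,N-diethyl-2-formyl-3,6-dimethoxy-4-methylbenzamide | CCN(CC)C(=O)c1c(C=O)c(OC)c(C)cc1OC | intermediate
11 | N,N-diethyl-2-(hydroxymethyl)-3,6-dimethoxy-4-methylbenzamide (not isolated) | CCN(CC)C(=O)c1c(CO)c(OC)c(C)cc1OC | intermediate
12 | 4,7-dimethoxy-5-methylisobenzofuran-1(3H)-one | COc1c(C)cc(OC)c2c1COC2=O | intermediate
13 | 4,7-dihydroxy-5-methylisobenzofuran-1(3H)-one | Cc1cc(O)c2C(=O)OCc2c1O | intermediate
14 | 7-(1-ethoxyethoxy)-4-hydroxy-5-methylisobenzofuran-1(3H)-one (racemic acetal) | CCOC(C)Oc1cc(C)c(O)c2COC(=O)c12 | intermediate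
15 | 1-bromo-3-methylbut-2-ene | CC(C)=CCBr | starting material
16 | 7-(1-ethoxyethoxy)-5-methyl-4-[(3-methylbut-2-en-1-yl)oxy]isobenzofuran-1(3H)-one (racemic acetal) | CCOC(C)Oc1cc(C)c(OCC=C(C)C)c2COC(=O)c12 | intermediate
17 | [7-(1-ethoxyethoxy)-2,2-dimethyl-2H-chromen-8-yl]lithium (not isolated) | CCOC(C)Oc1ccc2C=CC(C)(C)Oc2c1[Li] | intermediate
18 | lithium 1-aryl-1,3-dihydroisobenzofuran-1-olate, the adduct of 17 and 16 (not isolated; stereoisomer mixture) | CCOC(C)Oc1cc(C)c(OCC=C(C)C)c2COC(O[Li])(c3c(OC(C)OCC)ccc4C=CC(C)(C)Oc34)c12 | intermediate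
19 | [2-(1-ethoxyethoxy)-6-(hydroxymethyl)-4-methyl-5-(3-methylbut-2-enyloxy)phenyl][7-(1-ethoxyethoxy)-2,2-dimethyl-2H-chromen-8-yl]methanone (open tautomer; acetal stereoisomer mixture) | CCOC(C)Oc1cc(C)c(OCC=C(C)C)c(CO)c1C(=O)c1c(OC(C)OCC)ccc2C=CC(C)(C)Oc12 | intermediate
20 | 3-(1-ethoxyethoxy)-2-[7-(1-ethoxyethoxy)-2,2-dimethyl-2H-chromene-8-carbonyl]-5-methyl-6-(3-methylbut-2-enyloxy)benzaldehyde (acetal stereoisomer mixture) | CCOC(C)Oc1cc(C)c(OCC=C(C)C)c(C=O)c1C(=O)c1c(OC(C)OCC)ccc2C=CC(C)(C)Oc12 | intermediate
21 | 3-hydroxy-2-(7-hydroxy-2,2-dimethyl-2H-chromene-8-carbonyl)-5-methyl-6-[(3-methylbut-2-en-1-yl)oxy]benzaldehyde | CC(C)=CCOc1c(C)cc(O)c(C(=O)c2c(O)ccc3c2OC(C)(C)C=C3)c1C=O | target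

Total step count: 11. Longest linear sequence: 9 (steps 3 to 11).

Steps most likely to fail

Step 9. The hindered aryllithium may deprotonate the lactone at its benzylic CH2, or simply fail to add to the flanked carbonyl.
- The fallback sets out from 16 and comes back at 19. It offers the same carbon at the less hindered aldehyde level and reaches the ketone by oxidation.
- i-Bu2AlH (toluene, −78 °C) would reduce 16 to the lactol 7-(1-ethoxyethoxy)-5-methyl-4-(3-methylbut-2-enyloxy)-1,3-dihydroisobenzofuran-1-ol F1.
- Two equivalents of 17 would add to its open hydroxy-aldehyde form to give the diol [2-(1-ethoxyethoxy)-6-(hydroxymethyl)-4-methyl-5-(3-methylbut-2-enyloxy)phenyl][7-(1-ethoxyethoxy)-2,2-dimethyl-2H-chromen-8-yl]methanol F2.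
- TBSCl/imidazole would silylate only the primary alcohol, giving the mono-TBS ether of that diol F3.
- Dess–Martin oxidation of the benzhydrol would give the silyloxymethyl benzophenone F4, and Bu4NF in THF would release 19.

Step 7. Site selectivity between the two phenols may be poor, because O7–H is more acidic and less hindered but is also weakly hydrogen-bonded to the lactone carbonyl. Regioisomeric or double acetalisation would result.
- The fallback sets out from 6 and comes back at 16. It tells the two oxygens apart by the strong six-membered hydrogen bond of a salicylaldehyde.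
- LiN(i-Pr)2 (THF, −78 °C) would lithiate 6 between Br and OMe, and DMF would give 2-bromo-3,6-dimethoxy-5-methylbenzaldehyde F5.
- BBr3 would give 2-bromo-3,6-dihydroxy-5-methylbenzaldehyde F6.
- Ethyl vinyl ether/PPTS would acetalise only the non-chelated 3-OH, giving 2-bromo-3-(1-ethoxyethoxy)-6-hydroxy-5-methylbenzaldehyde F7.
- 15/K2CO3/DMF would then alkylate the chelated phenol, giving 2-bromo-3-(1-ethoxyethoxy)-5-methyl-6-(3-methylbut-2-enyloxy)benzaldehyde F8.
- NaBH4 would give [2-bromo-3-(1-ethoxyethoxy)-5-methyl-6-(3-methylbut-2-enyloxy)phenyl]methanol F9.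
- n-BuLi (2 equiv, −78 °C), CO2 and a dilute-acid work-up would carboxylate and lactonise. The acetal next to the new carboxylic acid would be lost in the same work-up, giving 7-hydroxy-5-methyl-4-(3-methylbut-2-enyloxy)isobenzofuran-1(3H)-one F10.
- The single phenol of F10 would be re-protected with ethyl vinyl ether/PPTS to give 16.

Step 1. A second annulation at C6 of 4 and self-condensation of the enal may erode the conversion of the mildly deactivated bromoresorcinol.
- The fallback sets out from 1 and comes back at 4. It replaces the condensation by O-alkylation and a sigmatropic cascade.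
- 3-Chloro-3-methylbut-1-yne, CuCl2 (catalytic) and DBU in MeCN at 0 °C would give the mono-ether 2-bromo-3-[(2-methylbut-3-yn-2-yl)oxy]phenol F11.
- Heating in xylene at 140 °C would trigger the aromatic propargyl Claisen rearrangement to the only free ortho carbon, followed by enolisation, a [1,5]-hydrogen shift to 3 and oxa-6π closure to 4.

Further compounds
F1 | step 9 | 7-(1-ethoxyethoxy)-5-methyl-4-(3-methylbut-2-enyloxy)-1,3-dihydroisobenzofuran-1-ol (stereoisomer mixture) | CCOC(C)Oc1cc(C)c(OCC=C(C)C)c2COC(O)c12
F2 | step 9 | [2-(1-ethoxyethoxy)-6-(hydroxymethyl)-4-methyl-5-(3-methylbut-2-enyloxy)phenyl][7-(1-ethoxyethoxy)-2,2-dimethyl-2H-chromen-8-yl]methanol (stereoisomer mixture) | CCOC(C)Oc1cc(C)c(OCC=C(C)C)c(CO)c1C(O)c1c(OC(C)OCC)ccc2C=CC(C)(C)Oc12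
F3 | step 9 | mono-TBS ether of F2 at the primary alcohol (stereoisomer mixture) | CCOC(C)Oc1cc(C)c(OCC=C(C)C)c(CO[Si](C)(C)C(C)(C)C)c1C(O)c1c(OC(C)OCC)ccc2C=CC(C)(C)Oc12
F4 | step 9 | [2-(tert-butyldimethylsilyloxymethyl)-6-(1-ethoxyethoxy)-4-methyl-3-(3-methylbut-2-enyloxy)phenyl][7-(1-ethoxyethoxy)-2,2-dimethyl-2H-chromen-8-yl]methanone | CCOC(C)Oc1cc(C)c(OCC=C(C)C)c(CO[Si](C)(C)C(C)(C)C)c1C(=O)c1c(OC(C)OCC)ccc2C=CC(C)(C)Oc12
F5 | step 7 | 2-bromo-3,6-dimethoxy-5-methylbenzaldehyde | COc1cc(C)c(OC)c(C=O)c1Br
F6 | step 7 | 2-bromo-3,6-dihydroxy-5-methylbenzaldehyde | Cc1cc(O)c(Br)c(C=O)c1O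
F7 | step 7 | 2-bromo-3-(1-ethoxyethoxy)-6-hydroxy-5-methylbenzaldehyde | CCOC(C)Oc1cc(C)c(O)c(C=O)c1Br
F8 | step 7 | 2-bromo-3-(1-ethoxyethoxy)-5-methyl-6-(3-methylbut-2-enyloxy)benzaldehyde | CCOC(C)Oc1cc(C)c(OCC=C(C)C)c(C=O)c1Br
F9 | step 7 | [2-bromo-3-(1-ethoxyethoxy)-5-methyl-6-(3-methylbut-2-enyloxy)phenyl]methanol | CCOC(C)Oc1cc(C)c(OCC=C(C)C)c(CO)c1Br
F10 | step 7 | 7-hydroxy-5-methyl-4-(3-methylbut-2-enyloxy)isobenzofuran-1(3H)-one | CC(C)=CCOc1c(C)cc(O)c2C(=O)OCc12
F11 | step 1 | 2-bromo-3-[(2-methylbut-3-yn-2-yl)oxy]phenol | C#CC(C)(C)Oc1cccc(O)c1Br
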